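## Retrosynthetic overview

1. The target is the bis(α‑linolenate) of (3R,3'R,6'R)‑lutein. The last operations are desilylation of lutein bis‑TBS ether and a double Steglich acylation.
2. Key disconnection C10–C11: a ring A C13 enyne (C7=C8–C9≡C10–H, no C19 yet) and a ring B C26 heptaenyl iodide (I–C11=C12…) are joined by a one‑pot zirconium‑catalysed syn‑methylalumination/Pd–Zn alkenyl–alkenyl coupling, which installs C19, the 9E alkene and the C10–C11 bond together.
3. Enabling feature: C9 is the methyl‑bearing carbon of an E‑trisubstituted alkene, and its partner C10 is a CH bonded directly to C11, the CH terminus of the E‑disubstituted C11=C12 alkene. The C7=C8–C9(CH3)=C10H unit on ring A is therefore the retron of a terminal alkyne, and C10–C11 that of an alkenylmetal/alkenyl iodide union.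
4. The C26 iodide comes from the same operation on the ring B enyne with excess symmetric C12 diiodide (double Takai olefination of the C10 dialdehyde). The ring B enyne comes from (R)‑α‑ionone (P450 hydroxylation sets C3'); the ring A enyne from (4R,6R)‑actinol (enol triflate, Heck reaction).
5. No ring is formed: rings A and B are taken intact from the chiral pool. Assembly order is ring B end, central C12 unit, ring A end.

Key step: step 10

Remark: (R)‑α‑ionone, (4R,6R)‑4‑hydroxy‑2,2,6‑trimethylcyclohexanone (actinol), all‑E 2,7‑dimethylocta‑2,4,6‑trienedial, methyl vinyl ketone and α‑linolenic acid are taken as commercial; carotenoid numbering is used (ring A C1–C6, chain C7–C15 and C15'–C7', ring B C6'–C1', C19 and C19' the methyls on C9 and C9'); all polyene work is done under argon in dim light.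

## Route

Step 1
Reactants: 1 (2E,4E,6E)‑2,7‑dimethylocta‑2,4,6‑trienedial
Product: 2 (1E,3E,5E,7E,9E)‑1,10‑diiodo‑3,8‑dimethyldeca‑1,3,5,7,9‑pentaene
Conditions: CHI3 (5 equiv), CrCl2 (16 equiv), THF–1,4‑dioxane, 0 °C to rt, dark
Reagents that add atoms: iodoform (CHI3), IC(I)I
Why: Takai iodo‑olefination, in which the gem‑dichromium species formed from CHI3 and CrCl2 adds to each α‑methyl enal and the β‑oxido organochromium adduct collapses with the substituents anti, so both new CH=CHI units should be E; no stereocentre is created.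

Step 2
Reactants: 3 (R)‑α‑ionone [(3E)‑4‑[(1R)‑2,6,6‑trimethylcyclohex‑2‑en‑1‑yl]but‑3‑en‑2‑one]
Product: 4 (3R,6R)‑3‑hydroxy‑α‑ionone [(3E)‑4‑[(1R,4R)‑4‑hydroxy‑2,6,6‑trimethylcyclohex‑2‑en‑1‑yl]but‑3‑en‑2‑one]
Conditions: cytochrome P450 monooxygenase (engineered CYP102A1 variant, cell‑free extract), NADP+ (cat.), glucose dehydrogenase, D‑glucose, air (O2), potassium phosphate buffer pH 7.5, 2% DMSO, 25 °C
Reagents that add atoms: dioxygen, O=O
Why: Enzymatic allylic C–H hydroxylation by a cytochrome P450 monooxygenase (hydrogen abstraction by the high‑valent iron–oxo species, then oxygen rebound); C3 is the only secondary allylic position not shielded by the gem‑dimethyl group, and the active site should present the C3–H anti to the pseudo‑axial C6 side chain, setting the 3R centre trans to the untouched C6 centre.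

Step 3
Reactants: 4 (3R,6R)‑3‑hydroxy‑α‑ionone
Product: 5 (3E)‑4‑[(1R,4R)‑4‑{[tert‑butyl(dimethyl)silyl]oxy}‑2,6,6‑trimethylcyclohex‑2‑en‑1‑yl]but‑3‑en‑2‑one
Conditions: TBSCl (1.3 equiv), imidazole (2.5 equiv), DMF, rt
Reagents that add atoms: tert‑butyldimethylsilyl chloride (TBSCl), CC(C)(C)[Si](C)(C)Cl
Why: Imidazole‑promoted O‑silylation of the secondary allylic alcohol takes place at oxygen only, so C3 and C6 keep their configuration and the hydroxyl is masked for the strong bases and AlMe3 that follow.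

Step 4
Reactants: 5 (3E)‑4‑[(1R,4R)‑4‑{[tert‑butyl(dimethyl)silyl]oxy}‑2,6,6‑trimethylcyclohex‑2‑en‑1‑yl]but‑3‑en‑2‑one
Product: 9 tert‑butyl({(1R,4R)‑4‑[(1E)‑but‑1‑en‑3‑yn‑1‑yl]‑3,5,5‑trimethylcyclohex‑2‑en‑1‑yl}oxy)dimethylsilane (ring B enyne), via ring B lithium enolate 6 (not isolated), via ring B enol phosphate 7 (not isolated), via ring B lithium acetylide 8 (not isolated)
Conditions: LiN(i‑Pr)2 (LDA, commercial solution, 1.1 equiv), THF, −78 °C; ClP(O)(OEt)2 (1.15 equiv), −78 °C to rt; then LDA (2.3 equiv), THF, −78 °C to rt; aq. NH4Cl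
Reagents that add atoms: none
Why: Methyl ketone‑to‑terminal alkyne conversion through the enol phosphate, in which kinetic deprotonation at the methyl group (not at the doubly allylic C6–H) at −78 °C, O‑phosphorylation and LDA‑induced β‑elimination of diethyl phosphate should give the enyne with the E‑alkene and both stereocentres untouched.

Step 5
Reactants: 9 ring B enyne; 2 (1E,3E,5E,7E,9E)‑1,10‑diiodo‑3,8‑dimethyldeca‑1,3,5,7,9‑pentaene
Product: 11 tert‑butyl({(1R,4R)‑4‑[(1E,3E,5E,7E,9E,11E,13E)‑14‑iodo‑3,7,12‑trimethyltetradeca‑1,3,5,7,9,11,13‑heptaen‑1‑yl]‑3,5,5‑trimethylcyclohex‑2‑en‑1‑yl}oxy)dimethylsilane (C26 iodide), via ring B dienylalane 10 (not isolated)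
Conditions: AlMe3 (2.5 equiv), Cp2ZrCl2 (0.3 equiv), ClCH2CH2Cl, 23 °C; volatiles removed in vacuo; then slow addition to 2 (3 equiv), Pd2(dba)3 (2.5 mol %), tri(2‑furyl)phosphine (10 mol %), ZnCl2 (0.2 equiv), THF–DMF, 23 °C, dark; excess 2 recovered
Reagents that add atoms: trimethylaluminium (AlMe3), C[Al](C)C
Why: One‑pot zirconium‑catalysed syn‑methylalumination of the terminal alkyne followed by Pd/Zn‑catalysed Negishi coupling of the alkenylalane with one C–I bond of the symmetric diiodide, mono‑coupling being favoured by the threefold excess of 2 and slow addition; syn addition fixes the new trisubstituted alkene as E, the coupling retains the geometry of both partners, and no stereocentre is formed.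

Step 6
Reactants: 12 (4R,6R)‑4‑hydroxy‑2,2,6‑trimethylcyclohexan‑1‑one (actinol)
Product: 13 (4R,6R)‑4‑{[tert‑butyl(dimethyl)silyl]oxy}‑2,2,6‑trimethylcyclohexan‑1‑one
Conditions: TBSCl (1.3 equiv), imidazole (2.5 equiv), DMF, rt
Reagents that add atoms: tert‑butyldimethylsilyl chloride (TBSCl), CC(C)(C)[Si](C)(C)Cl
Why: Imidazole‑promoted O‑silylation of the secondary alcohol leaves both stereocentres untouched and masks the hydroxyl for the enolate chemistry and AlMe3 that follow.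

Step 7
Reactants: 13 (4R,6R)‑4‑{[tert‑butyl(dimethyl)silyl]oxy}‑2,2,6‑trimethylcyclohexan‑1‑one
Product: 15 (4R)‑4‑{[tert‑butyl(dimethyl)silyl]oxy}‑2,6,6‑trimethylcyclohex‑1‑en‑1‑yl trifluoromethanesulfonate, via ketone lithium enolate 14 (not isolated)
Conditions: LDA (1.2 equiv), THF, −78 to 0 °C; then PhNTf2 (1.2 equiv), −78 °C to rt
Reagents that add atoms: N‑phenylbis(trifluoromethanesulfonimide) (PhNTf2), O=S(=O)(N(c1ccccc1)S(=O)(=O)C(F)(F)F)C(F)(F)F
Why: Enol triflate formation, in which LDA can remove only the single α‑hydrogen at C6 and O‑sulfonylation of the tetrasubstituted enolate erases the C6 centre on purpose, while the silyloxy‑bearing C4 (the future C3, R) is remote and retained.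

Step 8
Reactants: 15 (4R)‑4‑{[tert‑butyl(dimethyl)silyl]oxy}‑2,6,6‑trimethylcyclohex‑1‑en‑1‑yl trifluoromethanesulfonate; 16 methyl vinyl ketone (but‑3‑en‑2‑one)
Product: 17 (3E)‑4‑[(4R)‑4‑{[tert‑butyl(dimethyl)silyl]oxy}‑2,6,6‑trimethylcyclohex‑1‑en‑1‑yl]but‑3‑en‑2‑one [(3R)‑3‑silyloxy‑β‑ionone]
Conditions: 16 (3 equiv), Pd(OAc)2 (5 mol %), PPh3 (10 mol %), Et3N (2 equiv), DMF, 70 °C
Reagents that add atoms: none
Why: Mizoroki–Heck reaction, in which oxidative addition of the alkenyl triflate to zerovalent palladium, syn insertion of the enone and syn β‑hydride elimination should give the E‑dienone; no stereocentre is formed and the silyl ether is inert.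

Step 9
Reactants: 17 (3R)‑3‑silyloxy‑β‑ionone
Product: 21 tert‑butyl({(1R)‑4‑[(1E)‑but‑1‑en‑3‑yn‑1‑yl]‑3,5,5‑trimethylcyclohex‑3‑en‑1‑yl}oxy)dimethylsilane (ring A enyne), via ring A lithium enolate 18 (not isolated), via ring A enol phosphate 19 (not isolated), via ring A lithium acetylide 20 (not isolated)
Conditions: LDA (1.1 equiv), THF, −78 °C; ClP(O)(OEt)2 (1.15 equiv), −78 °C to rt; then LDA (2.3 equiv), THF, −78 °C to rt; aq. NH4Cl
Reagents that add atoms: none
Why: The same methyl ketone‑to‑alkyne conversion through the enol phosphate (kinetic enolisation, O‑phosphorylation, β‑elimination) on a β‑ionone‑type dienone, which has no epimerisable centre near the side chain; the C3 silyloxy stereocentre is remote and untouched.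

Step 10
Reactants: 21 ring A enyne; 11 C26 iodide
Product: 23 (3R,3'R,6'R)‑3,3'‑bis{[tert‑butyl(dimethyl)silyl]oxy}‑β,ε‑carotene (lutein bis‑TBS ether), via ring A dienylalane 22 (not isolated)
Conditions: AlMe3 (2.5 equiv), Cp2ZrCl2 (0.3 equiv), ClCH2CH2Cl, 23 °C; volatiles removed in vacuo; then 11 (0.8 equiv), Pd2(dba)3 (2.5 mol %), tri(2‑furyl)phosphine (10 mol %), ZnCl2 (0.2 equiv), THF–DMF, 23 °C, dark
Reagents that add atoms: trimethylaluminium (AlMe3), C[Al](C)C
Why: Cp2ZrCl2 and AlMe3 generate a cationic methylzirconocene–aluminate that adds methyl and metal syn across the terminal C9≡C10 bond of 21, methyl to the internal C9 (creating C19) and metal to the terminal C10, and after Zr‑to‑Al exchange the (9E)‑dienylalane 22 transmetalates through zinc to the alkenylpalladium formed by oxidative addition of zerovalent palladium into the C11–I bond of 11, reductive elimination then forming the C10–C11 σ bond. The closest known reaction type is the one‑pot Negishi carboalumination/Pd–Zn cross‑coupling of conjugated enynes with alkenyl halides used for retinoid and carotene chains, applied here to a silyloxy enyne and a heptaenyl iodide. No ring is closed and no stereocentre is created; the stereochemical elements formed or transferred are the 9E alkene (fixed by the syn addition) and the 11E alkene (retention in oxidative addition and reductive elimination). The step needs regioselective methyl delivery (secured by the terminal, conjugated alkyne, which sends the metal to the unsubstituted carbon), chemoselectivity for the alkyne over the ring alkenes, the polyene and the silyl ethers (AlMe3 does not carbometalate these alkenes at 23 °C and is inert to TBS ethers, which is why the hydroxyls are carried as silyl ethers and not as esters), and a room‑temperature coupling in the dark so that the all‑E heptaene is not isomerised. The C3, C3' and C6' centres are remote from the reacting carbons and are carried through unchanged.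

Step 11
Reactants: 23 lutein bis‑TBS ether
Product: 24 (3R,3'R,6'R)‑β,ε‑carotene‑3,3'‑diol (lutein)
Conditions: n‑Bu4NF (TBAF, 4 equiv), THF, 0 °C to rt, dark; water work‑up
Reagents that add atoms: none
Why: Fluoride‑induced cleavage of both Si–O bonds (desilylation driven by the strong Si–F bond) under non‑acidic conditions leaves the acid‑labile allylic C3'–O bond, the three stereocentres and the all‑E polyene unchanged.

Step 12
Reactants: 24 lutein; 25 α‑linolenic acid [(9Z,12Z,15Z)‑octadeca‑9,12,15‑trienoic acid]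
Product: 26 (3R,3'R,6'R)‑β,ε‑carotene‑3,3'‑diyl bis[(9Z,12Z,15Z)‑octadeca‑9,12,15‑trienoate] (target)
Conditions: 25 (2.6 equiv), DCC (2.8 equiv), DMAP (0.4 equiv), CH2Cl2, 0 °C to rt, argon, dark
Reagents that add atoms: none
Why: Steglich esterification (carbodiimide activation, DMAP acyl transfer) acylates both secondary hydroxyls at oxygen with retention at C3 and C3', and its neutral room‑temperature conditions should avoid ionisation of the allylic C3'–O bond and isomerisation of the skipped Z,Z,Z‑trienes and of the all‑E polyene.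

## Compound list

1 | (2E,4E,6E)‑2,7‑dimethylocta‑2,4,6‑trienedial | O=C/C(C)=C/C=C/C=C(C)/C=O | starting material
2 | (1E,3E,5E,7E,9E)‑1,10‑diiodo‑3,8‑dimethyldeca‑1,3,5,7,9‑pentaene | I/C=C/C(C)=C/C=C/C=C(C)/C=C/I | intermediate
3 | (R)‑α‑ionone, (3E)‑4‑[(1R)‑2,6,6‑trimethylcyclohex‑2‑en‑1‑yl]but‑3‑en‑2‑one | CC(=O)/C=C/[C@H]1C(C)=CCCC1(C)C | starting material
4 | (3R,6R)‑3‑hydroxy‑α‑ionone, (3E)‑4‑[(1R,4R)‑4‑hydroxy‑2,6,6‑trimethylcyclohex‑2‑en‑1‑yl]but‑3‑en‑2‑one | CC(=O)/C=C/[C@H]1C(C)=C[C@H](O)CC1(C)C | intermediate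
5 | (3E)‑4‑[(1R,4R)‑4‑{[tert‑butyl(dimethyl)silyl]oxy}‑2,6,6‑trimethylcyclohex‑2‑en‑1‑yl]but‑3‑en‑2‑one | CC(=O)/C=C/[C@H]1C(C)=C[C@H](O[Si](C)(C)C(C)(C)C)CC1(C)C | intermediate
6 | lithium (3E)‑4‑[(1R,4R)‑4‑{[tert‑butyl(dimethyl)silyl]oxy}‑2,6,6‑trimethylcyclohex‑2‑en‑1‑yl]buta‑1,3‑dien‑2‑olate (ring B lithium enolate, not isolated) | [Li+].[O-]C(=C)/C=C/[C@H]1C(C)=C[C@H](O[Si](C)(C)C(C)(C)C)CC1(C)C | intermediate
7 | diethyl (3E)‑4‑[(1R,4R)‑4‑{[tert‑butyl(dimethyl)silyl]oxy}‑2,6,6‑trimethylcyclohex‑2‑en‑1‑yl]buta‑1,3‑dien‑2‑yl phosphate (ring B enol phosphate, not isolated) | C=C(OP(=O)(OCC)OCC)/C=C/[C@H]1C(C)=C[C@H](O[Si](C)(C)C(C)(C)C)CC1(C)C | intermediate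
8 | lithium acetylide of 9 (ring B lithium acetylide, not isolated) | [Li+].[C-]#C/C=C/[C@H]1C(C)=C[C@H](O[Si](C)(C)C(C)(C)C)CC1(C)C | intermediate
9 | tert‑butyl({(1R,4R)‑4‑[(1E)‑but‑1‑en‑3‑yn‑1‑yl]‑3,5,5‑trimethylcyclohex‑2‑en‑1‑yl}oxy)dimethylsilane (ring B enyne) | C#C/C=C/[C@H]1C(C)=C[C@H](O[Si](C)(C)C(C)(C)C)CC1(C)C | intermediate
10 | {(1E,3E)‑4‑[(1R,4R)‑4‑{[tert‑butyl(dimethyl)silyl]oxy}‑2,6,6‑trimethylcyclohex‑2‑en‑1‑yl]‑2‑methylbuta‑1,3‑dien‑1‑yl}(dimethyl)alumane (ring B dienylalane, not isolated) | C[Al](C)/C=C(C)/C=C/[C@H]1C(C)=C[C@H](O[Si](C)(C)C(C)(C)C)CC1(C)C | intermediate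
11 | tert‑butyl({(1R,4R)‑4‑[(1E,3E,5E,7E,9E,11E,13E)‑14‑iodo‑3,7,12‑trimethyltetradeca‑1,3,5,7,9,11,13‑heptaen‑1‑yl]‑3,5,5‑trimethylcyclohex‑2‑en‑1‑yl}oxy)dimethylsilane (C26 iodide) | I/C=C/C(C)=C/C=C/C=C(C)/C=C/C=C(C)/C=C/[C@H]1C(C)=C[C@H](O[Si](C)(C)C(C)(C)C)CC1(C)C | intermediate
12 | (4R,6R)‑4‑hydroxy‑2,2,6‑trimethylcyclohexan‑1‑one (actinol) | O=C1[C@H](C)C[C@@H](O)CC1(C)C | starting material
13 | (4R,6R)‑4‑{[tert‑butyl(dimethyl)silyl]oxy}‑2,2,6‑trimethylcyclohexan‑1‑one | O=C1[C@H](C)C[C@@H](O[Si](C)(C)C(C)(C)C)CC1(C)C | intermediate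
14 | lithium (4R)‑4‑{[tert‑butyl(dimethyl)silyl]oxy}‑2,6,6‑trimethylcyclohex‑1‑en‑1‑olate (ketone lithium enolate, not isolated) | [Li+].[O-]C1=C(C)C[C@@H](O[Si](C)(C)C(C)(C)C)CC1(C)C | intermediate
15 | (4R)‑4‑{[tert‑butyl(dimethyl)silyl]oxy}‑2,6,6‑trimethylcyclohex‑1‑en‑1‑yl trifluoromethanesulfonate | FC(F)(F)S(=O)(=O)OC1=C(C)C[C@@H](O[Si](C)(C)C(C)(C)C)CC1(C)C | intermediate
16 | methyl vinyl ketone (but‑3‑en‑2‑one) | C=CC(C)=O | starting material
17 | (3E)‑4‑[(4R)‑4‑{[tert‑butyl(dimethyl)silyl]oxy}‑2,6,6‑trimethylcyclohex‑1‑en‑1‑yl]but‑3‑en‑2‑one | CC(=O)/C=C/C1=C(C)C[C@@H](O[Si](C)(C)C(C)(C)C)CC1(C)C | intermediate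
18 | lithium (3E)‑4‑[(4R)‑4‑{[tert‑butyl(dimethyl)silyl]oxy}‑2,6,6‑trimethylcyclohex‑1‑en‑1‑yl]buta‑1,3‑dien‑2‑olate (ring A lithium enolate, not isolated) | [Li+].[O-]C(=C)/C=C/C1=C(C)C[C@@H](O[Si](C)(C)C(C)(C)C)CC1(C)C | intermediate
19 | diethyl (3E)‑4‑[(4R)‑4‑{[tert‑butyl(dimethyl)silyl]oxy}‑2,6,6‑trimethylcyclohex‑1‑en‑1‑yl]buta‑1,3‑dien‑2‑yl phosphate (ring A enol phosphate, not isolated) | C=C(OP(=O)(OCC)OCC)/C=C/C1=C(C)C[C@@H](O[Si](C)(C)C(C)(C)C)CC1(C)C | intermediate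
20 | lithium acetylide of 21 (ring A lithium acetylide, not isolated) | [Li+].[C-]#C/C=C/C1=C(C)C[C@@H](O[Si](C)(C)C(C)(C)C)CC1(C)C | intermediate
21 | tert‑butyl({(1R)‑4‑[(1E)‑but‑1‑en‑3‑yn‑1‑yl]‑3,5,5‑trimethylcyclohex‑3‑en‑1‑yl}oxy)dimethylsilane (ring A enyne) | C#C/C=C/C1=C(C)C[C@@H](O[Si](C)(C)C(C)(C)C)CC1(C)C | intermediate
22 | {(1E,3E)‑4‑[(4R)‑4‑{[tert‑butyl(dimethyl)silyl]oxy}‑2,6,6‑trimethylcyclohex‑1‑en‑1‑yl]‑2‑methylbuta‑1,3‑dien‑1‑yl}(dimethyl)alumane (ring A dienylalane, not isolated) | C[Al](C)/C=C(C)/C=C/C1=C(C)C[C@@H](O[Si](C)(C)C(C)(C)C)CC1(C)C | intermediate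
23 | (3R,3'R,6'R)‑3,3'‑bis{[tert‑butyl(dimethyl)silyl]oxy}‑β,ε‑carotene (lutein bis‑TBS ether) | CC(C)(C)[Si](C)(C)O[C@@H]1CC(C)=C(/C=C/C(C)=C/C=C/C(C)=C/C=C/C=C(C)/C=C/C=C(C)/C=C/[C@H]2C(C)=C[C@H](O[Si](C)(C)C(C)(C)C)CC2(C)C)C(C)(C)C1 | intermediate
24 | (3R,3'R,6'R)‑β,ε‑carotene‑3,3'‑diol (lutein) | O[C@@H]1CC(C)=C(/C=C/C(C)=C/C=C/C(C)=C/C=C/C=C(C)/C=C/C=C(C)/C=C/[C@H]2C(C)=C[C@H](O)CC2(C)C)C(C)(C)C1 | intermediate
25 | α‑linolenic acid, (9Z,12Z,15Z)‑octadeca‑9,12,15‑trienoic acid | CC/C=C\C/C=C\C/C=C\CCCCCCCC(=O)O | starting material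
26 | (3R,3'R,6'R)‑β,ε‑carotene‑3,3'‑diyl bis[(9Z,12Z,15Z)‑octadeca‑9,12,15‑trienoate] | CC/C=C\C/C=C\C/C=C\CCCCCCCC(=O)O[C@@H]1CC(C)=C(/C=C/C(C)=C/C=C/C(C)=C/C=C/C=C(C)/C=C/C=C(C)/C=C/[C@H]2C(C)=C[C@H](OC(=O)CCCCCCC/C=C\C/C=C\C/C=C\CC)CC2(C)C)C(C)(C)C1 | target

## Step count and risks

Total step count: 12.
Longest linear sequence: 7 steps (steps 2, 3, 4, 5, 10, 11 and 12 from 3; the branch from 12 through steps 6 to 12 is of equal length).

Steps most likely to fail:

Step 5. Mono‑selectivity may be lost: once one C–I bond has coupled, the remaining C–I bond of the product undergoes oxidative addition about as readily as those of 2. The long handling needed to separate polyenyl iodides also invites E/Z isomerisation. The fallback replaces control by stoichiometry with control by halogen chemoselectivity; it sets out from 1 and rejoins the route at 23. Dialdehyde 1, used in excess, would be converted by a single Takai olefination (CHI3, CrCl2) into (2E,4E,6E,8E)‑9‑iodo‑2,7‑dimethylnona‑2,4,6,8‑tetraenal F1, unreacted 1 being recovered thanks to its much higher polarity. A second Takai‑type olefination with CHBr3 and CrBr2 would give (1E,3E,5E,7E,9E)‑1‑bromo‑10‑iodo‑3,8‑dimethyldeca‑1,3,5,7,9‑pentaene F2. Alane 10 (one equivalent) should then couple only at the C–I bond, oxidative addition to C–I being much faster than to C–Br, to give the C26 bromide tert‑butyl({(1R,4R)‑4‑[(1E,3E,5E,7E,9E,11E,13E)‑14‑bromo‑3,7,12‑trimethyltetradeca‑1,3,5,7,9,11,13‑heptaen‑1‑yl]‑3,5,5‑trimethylcyclohex‑2‑en‑1‑yl}oxy)dimethylsilane F3. F3 would take the place of 11 in step 10 (same catalyst system, 23 to 40 °C) and deliver 23.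

Step 2. Conversion may stall on preparative scale, oxidation may occur at other positions or continue to the enone, and oxygen rebound may show insufficient facial selectivity. The fallback is a chemical oxidation–reduction sequence that sets out from 3 and comes back at 4. Ketalisation (ethylene glycol, HC(OMe)3, cat. p‑TsOH) would give 2‑methyl‑2‑{(E)‑2‑[(1R)‑2,6,6‑trimethylcyclohex‑2‑en‑1‑yl]ethenyl}‑1,3‑dioxolane F4. Allylic oxidation at C3 (t‑BuOOH, aq. NaOCl, MeCN, 0 °C) would give (4R)‑3,5,5‑trimethyl‑4‑[(E)‑2‑(2‑methyl‑1,3‑dioxolan‑2‑yl)ethenyl]cyclohex‑2‑en‑1‑one F5. Reduction with LiBH(s‑Bu)3 at −78 °C is expected to deliver hydride anti to the pseudo‑axial C1 methyl and hence give the alcohol trans to the pseudo‑axial C6 side chain, (1R,4R)‑3,5,5‑trimethyl‑4‑[(E)‑2‑(2‑methyl‑1,3‑dioxolan‑2‑yl)ethenyl]cyclohex‑2‑en‑1‑ol F6; any cis epimer would be removed by chromatography. Mild hydrolysis of the dioxolane (PPTS, aqueous acetone) would return 4.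

Step 10. Methylalumination of the silyloxy enyne may be incomplete or regiochemically imperfect, methyl may transfer in place of the dienyl group, and the heptaenyl iodide may isomerise or decompose in the presence of Lewis‑acidic aluminium and zinc species before oxidative addition. The fallback forms the same C10–C11 bond from an isolated, purified tin reagent under neutral Stille conditions; it sets out from 21 and comes back at 23. Enyne 21 would be methylaluminated as before and alane 22 quenched with I2 to give tert‑butyl({(1R)‑4‑[(1E,3E)‑4‑iodo‑3‑methylbuta‑1,3‑dien‑1‑yl]‑3,5,5‑trimethylcyclohex‑3‑en‑1‑yl}oxy)dimethylsilane F7. Iodine–lithium exchange (t‑BuLi, THF, −78 °C) and trapping with Bu3SnCl would give tert‑butyl(dimethyl)({(1R)‑3,5,5‑trimethyl‑4‑[(1E,3E)‑3‑methyl‑4‑(tributylstannyl)buta‑1,3‑dien‑1‑yl]cyclohex‑3‑en‑1‑yl}oxy)silane F8. Stille coupling of F8 with 11 (Pd2(dba)3, AsPh3, NMP, rt to 40 °C, dark) would give 23.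

## Further compounds

F1 | step 5 | (2E,4E,6E,8E)‑9‑iodo‑2,7‑dimethylnona‑2,4,6,8‑tetraenal | O=C/C(C)=C/C=C/C=C(C)/C=C/I
F2 | step 5 | (1E,3E,5E,7E,9E)‑1‑bromo‑10‑iodo‑3,8‑dimethyldeca‑1,3,5,7,9‑pentaene | Br/C=C/C(C)=C/C=C/C=C(C)/C=C/I
F3 | step 5 | tert‑butyl({(1R,4R)‑4‑[(1E,3E,5E,7E,9E,11E,13E)‑14‑bromo‑3,7,12‑trimethyltetradeca‑1,3,5,7,9,11,13‑heptaen‑1‑yl]‑3,5,5‑trimethylcyclohex‑2‑en‑1‑yl}oxy)dimethylsilane | Br/C=C/C(C)=C/C=C/C=C(C)/C=C/C=C(C)/C=C/[C@H]1C(C)=C[C@H](O[Si](C)(C)C(C)(C)C)CC1(C)C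
F4 | step 2 | 2‑methyl‑2‑{(E)‑2‑[(1R)‑2,6,6‑trimethylcyclohex‑2‑en‑1‑yl]ethenyl}‑1,3‑dioxolane | CC1(/C=C/[C@H]2C(C)=CCCC2(C)C)OCCO1
F5 | step 2 | (4R)‑3,5,5‑trimethyl‑4‑[(E)‑2‑(2‑methyl‑1,3‑dioxolan‑2‑yl)ethenyl]cyclohex‑2‑en‑1‑one | CC1(/C=C/[C@H]2C(C)=CC(=O)CC2(C)C)OCCO1
F6 | step 2 | (1R,4R)‑3,5,5‑trimethyl‑4‑[(E)‑2‑(2‑methyl‑1,3‑dioxolan‑2‑yl)ethenyl]cyclohex‑2‑en‑1‑ol | CC1(/C=C/[C@H]2C(C)=C[C@H](O)CC2(C)C)OCCO1
F7 | step 10 | tert‑butyl({(1R)‑4‑[(1E,3E)‑4‑iodo‑3‑methylbuta‑1,3‑dien‑1‑yl]‑3,5,5‑trimethylcyclohex‑3‑en‑1‑yl}oxy)dimethylsilane | I/C=C(C)/C=C/C1=C(C)C[C@@H](O[Si](C)(C)C(C)(C)C)CC1(C)C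
F8 | step 10 | tert‑butyl(dimethyl)({(1R)‑3,5,5‑trimethyl‑4‑[(1E,3E)‑3‑methyl‑4‑(tributylstannyl)buta‑1,3‑dien‑1‑yl]cyclohex‑3‑en‑1‑yl}oxy)silane | CCCC[Sn](CCCC)(CCCC)/C=C(C)/C=C/C1=C(C)C[C@@H](O[Si](C)(C)C(C)(C)C)CC1(C)C
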